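The germacrane carbocycle is read backwards through a [3,3] shift: its two ring-trans alkenes, C1(10) and C4(5), flank the C2–C3 bond as a 1,5-diene, and the stereotriad C6(O)/C7(C)/C8(O) on the other half of the ring is mutually trans. Cutting C2–C3 while joining C5 to C10, and letting oxygen stand in for the C14 methyl, therefore gives a cyclohexanol in which the groups on C5 to C8 and the C10 vinyl are all equatorial, with vinyl and E-alkoxyvinyl trans on adjacent carbons. A single anionic oxy-Cope step on that alcohol builds the ten-membered ring, both E alkenes and the C3 centre, and its enolate is caught as a triflate for methyl coupling.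

Key step: step 17

Remarks on the chemistry
- Carbons carry germacrane numbers from the start: cyclohexane = C5 to C10, arm = C11/C12, propiolate = C3/C4/C15, vinyl reagent = C1/C2. Faces are given relative to the C7 arm. "Alkoxypropenyl group" means 1-(4-methoxybenzyloxy)-3-(triisopropylsilyloxy)prop-1-en-2-yl, bonded through C4 with OPMB cis to the ring carbon.
- Assumption: the (R,R)-amide is taken to remove the proton that leads to the (S)-enol silane, as with 4-alkylcyclohexanones; if the sense proves opposite, the (S,S)-amine is used instead.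
- All enol-ether intermediates (5, 6, 16 to 23) are kept free of acid and purified on Et3N-washed silica. After step 17 nothing is heated above about 40 °C.

Step 1
Reactants: 1 methyl propiolate
Product: 2 methyl (E)-3-(4-methoxybenzyloxy)acrylate
Conditions: 4-methoxybenzyl alcohol, DABCO (10 mol%), CH2Cl2, 0 °C to rt
Reagents that add atoms: 4-methoxybenzyl alcohol, COc1ccc(CO)cc1
Why: Amine-catalysed oxa-Michael addition to the ynoate (through the ammonium allenolate) is a reliable route to E 3-alkoxyacrylates and brings in the future C3 oxygen already protected.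

Step 2
Reactants: 2 methyl (E)-3-(4-methoxybenzyloxy)acrylate
Product: 4 methyl (Z)-2-iodo-3-(4-methoxybenzyloxy)acrylate, via iodo acetoxy acetal 3 (not isolated)
Conditions: NIS, AcOH, CH2Cl2, rt; then Et3N, rt
Reagents that add atoms: N-iodosuccinimide, O=C1CCC(=O)N1I
Why: Electrophilic iodination of the enol ether with acetate capture, followed by base-induced loss of acetic acid, is the standard iodination–elimination of 3-alkoxyacrylates and should give the more stable Z iodide with iodine cis to the ether oxygen.

Step 3
Reactants: 4 methyl (Z)-2-iodo-3-(4-methoxybenzyloxy)acrylate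
Product: 5 (Z)-2-iodo-3-(4-methoxybenzyloxy)prop-2-en-1-ol
Conditions: iBu2AlH, CH2Cl2, −78 °C; aq. potassium sodium tartrate
Reagents that add atoms: none
Why: Aluminium hydride reduction of the ester to the allylic alcohol at low temperature leaves the vinyl iodide and the enol ether geometry untouched, and the basic work-up protects the acid-labile product.

Step 4
Reactants: 5 (Z)-2-iodo-3-(4-methoxybenzyloxy)prop-2-en-1-ol
Product: 6 (Z)-2-iodo-3-(4-methoxybenzyloxy)allyl triisopropylsilyl ether
Conditions: TIPSCl, imidazole, DMF, 0 °C to rt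
Reagents that add atoms: triisopropylsilyl chloride, CC(C)[Si](Cl)(C(C)C)C(C)C
Why: Standard silylation of a primary alcohol, with the bulky TIPS group chosen because it neither migrates to a nearby alkoxide nor leaves from the neighbouring vinyl anion in later steps.

Step 5
Reactants: 7 ethyl 2-(4-oxocyclohexyl)acetate
Product: 8 ethyl 2-[(1S)-4-(trimethylsilyloxy)cyclohex-3-en-1-yl]acetate
Conditions: (R,R)-bis(1-phenylethyl)amine, n-BuLi, LiCl, TMSCl (in situ), THF, −100 °C
Reagents that add atoms: chlorotrimethylsilane, C[Si](C)(C)Cl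
Why: Enantiotopic α-deprotonation of the 4-substituted cyclohexanone by the chiral lithium amide with internal silyl quench sets C7 as the only stereocentre, the ketone being deprotonated far faster than the ester.

Step 6
Reactants: 8 ethyl 2-[(1S)-4-(trimethylsilyloxy)cyclohex-3-en-1-yl]acetate
Product: 9 ethyl 2-[(1R)-4-oxocyclohex-2-en-1-yl]acetate
Conditions: Pd(OAc)2 (10 mol%), O2 (1 atm), DMSO, rt
Reagents that add atoms: none
Why: Saegusa oxidation (palladium enolate, β-hydride elimination, aerobic turnover) places the enone double bond on the side already fixed by the enol ether (C8=C9) without touching C7.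

Step 7
Reactants: 9 ethyl 2-[(1R)-4-oxocyclohex-2-en-1-yl]acetate
Product: 10 C8,C9-epoxy ketone with the oxirane trans to the C7 arm
Conditions: t-BuOOH (decane), DBU, CH2Cl2, 0 °C to rt
Reagents that add atoms: tert-butyl hydroperoxide, CC(C)(C)OO
Why: In this Weitz–Scheffer epoxidation the peroxide anion adds to C8 anti to the adjacent C7 arm and the enolate closes the oxirane on the same face, which sets C8 and C9 trans to the arm, masks the C8 hydroxyl and blocks enolisation toward C9.

Step 8
Reactants: 10 C8,C9-epoxy ketone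
Product: 11 trimethylsilyl enol ether of 10 toward C5
Conditions: LiN(SiMe3)2, TMSCl (in situ), THF, −78 °C
Reagents that add atoms: chlorotrimethylsilane, C[Si](C)(C)Cl
Why: Kinetic enolate formation with internal silyl trapping can only occur toward C5, because C9 is an oxirane carbon, and the cold amide base spares the ester.

Step 9
Reactants: 11 trimethylsilyl enol ether of 10
Product: 12 C5=C6 enone carrying the C8,C9-oxirane
Conditions: Pd(OAc)2 (1.05 equiv), MeCN, rt
Reagents that add atoms: none
Why: Saegusa oxidation under neutral conditions introduces the C5=C6 double bond without exposing the product, whose C7 hydrogen is vinylogously acidic, to base.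

Step 10
Reactants: 12 C5=C6 epoxy enone
Product: 13 5-iodo epoxy enone
Conditions: I2, pyridine, CH2Cl2, 0 °C to rt
Reagents that add atoms: iodine, II
Why: α-Iodination of the enone by the iodine–pyridine addition–elimination sequence uses a base too weak to deprotonate C7, which would open the oxirane and aromatise the ring.

Step 11
Reactants: 6 (Z)-2-iodo-3-(4-methoxybenzyloxy)allyl triisopropylsilyl ether, 13 5-iodo epoxy enone
Product: 16 epoxy enone bearing the E-alkoxypropenyl group on C5, via alkenyllithium 14 (not isolated), via alkenylzinc bromide 15 (not isolated)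
Conditions: 6, t-BuLi (2 equiv), Et2O, −78 °C; ZnBr2, THF, −78 to 0 °C; then 13, Pd2(dba)3 (2.5 mol%), P(2-furyl)3 (10 mol%), THF/DMF, rt
Reagents that add atoms: none
Why: In this Negishi coupling, iodine–lithium exchange with retention gives a vinyllithium stabilised by the cis alkoxy group, zinc transmetalation makes it a non-basic nucleophile that tolerates ester, oxirane and the acidic C7 hydrogen, and palladium catalysis forms C4–C5 with both alkene geometries retained.

Step 12
Reactants: 16 C5-alkenylated epoxy enone
Product: 17 syn bis-epoxy ketone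
Conditions: t-BuOOH (decane), DBU, CH2Cl2, −20 to 0 °C
Reagents that add atoms: tert-butyl hydroperoxide, CC(C)(C)OO
Why: A second Weitz–Scheffer epoxidation attacks C6 anti to the adjacent C7 arm, so the new oxirane lies on the face of the first one and sets C5 and C6, while the electron-rich enol ether does not react with a nucleophilic oxidant.

Step 13
Reactants: 17 syn bis-epoxy ketone
Product: 18 all-equatorial keto diol
Conditions: SmI2 (4.5 equiv), THF/MeOH, −90 °C; NaH2PO4/Na2HPO4 buffer (pH 7)
Reagents that add atoms: none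
Why: SmI2 reduction of α,β-epoxy ketones (ketyl formation, cleavage of the Cα–O bond, protonation of the samarium enolate by methanol) should open both oxiranes in turn with retention at C6 and C8, and axial protonation at C5 places the alkenyl group equatorial, which is also the thermodynamic epimer.

Step 14
Reactants: 18 keto diol
Product: 19 8-O-triethylsilyl ether
Conditions: TESCl (1.05 equiv), imidazole, CH2Cl2, −40 °C
Reagents that add atoms: chlorotriethylsilane, CC[Si](Cl)(CC)CC
Why: Silylation with a slight excess of TESCl at low temperature should select the C8 hydroxyl, which has a CH2 neighbour, over the C6 hydroxyl flanked by two branched carbons.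

Step 15
Reactants: 19 8-O-triethylsilyl ether
Product: 20 6-O-TBS 8-O-TES ketone (5R,6S,7R,8S)
Conditions: TBSOTf, 2,6-lutidine, CH2Cl2, −78 °C
Reagents that add atoms: tert-butyldimethylsilyl triflate, CC(C)(C)[Si](C)(C)OS(=O)(=O)C(F)(F)F
Why: The reactive silyl triflate with a hindered pyridine base silylates the remaining hindered C6 hydroxyl at −78 °C without enolising the ketone or touching the enol ether.

Step 16
Reactants: 20 6-O-TBS 8-O-TES ketone, 21 vinylmagnesium bromide
Product: 23 C10 vinyl carbinol (5R,6S,7R,8S,10R), via vinylcerium dichloride 22 (not isolated)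
Conditions: CeCl3 (anhydrous), CH2=CHMgBr, THF, −78 °C; then 20, −78 °C
Reagents that add atoms: none
Why: Organocerium 1,2-addition is nucleophilic but scarcely basic, so the acidic C5 hydrogen, the β-silyloxy groups and the ester are spared, and equatorial attack on the chair ketone sets C10 with vinyl trans to the C5 alkenyl group and the hydroxyl axial.

Step 17
Reactants: 23 C10 vinyl carbinol
Product: 26 ten-membered enol triflate (3R,6R,7R,8S), via potassium alkoxide 24 (not isolated), via potassium enolate 25 (not isolated)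
Conditions: KN(SiMe3)2 (1.05 equiv), 18-crown-6, THF, 0 °C to rt; then −78 °C, N-(5-chloro-2-pyridyl)triflimide
Reagents that add atoms: N-(5-chloro-2-pyridyl)bis(trifluoromethanesulfonimide), O=S(=O)(N(c1ccc(Cl)cn1)S(=O)(=O)C(F)(F)F)C(F)(F)F
Why: Deprotonation gives alkoxide 24, whose axial C10 oxide weakens the adjacent C5–C10 bond so that the [3,3] shift (C5–C10 breaks, C2–C3 forms) runs near room temperature and ends irreversibly in the C1(10) enolate 25, which is O-sulfonylated in the cold; this is the anionic oxy-Cope rearrangement of a trans-1,2-dialkenylcyclohexanol followed by enolate triflation. The ten-membered ring is not closed end to end but arises by four-carbon ring expansion through a chair-like six-centre transition state fused to the cyclohexane chair, so no high dilution is needed. Because the two alkenyl groups are trans-diequatorial, C6 and C9 sit pseudo-equatorial on that chair and both new double bonds, C4(5) and C1(10), come out ring-trans. The only new stereocentre, C3, is set by suprafacial transfer from C5 through the same chair, in which the E enol ether places OPMB pseudo-axial and so gives 3R. The step needs chair over boat, a single face of the enol ether and an enolate that stays on the C1 side, and these are secured by the all-equatorial ring, the Z geometry fixed in 6, one equivalent of base, poor silyloxy leaving groups on C6 and C8 and immediate triflation at −78 °C.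

Step 18
Reactants: 26 ten-membered enol triflate
Product: 27 (1(10)E,4E)-germacradiene with C14 methyl
Conditions: MeZnCl, Pd(PPh3)4 (5 mol%), THF, rt
Reagents that add atoms: methylzinc chloride, C[Zn]Cl
Why: Negishi coupling of the enol triflate with methylzinc chloride replaces the oxygen by the C14 methyl with retention of the ring-trans geometry, and the fast transmetalation, low basicity and room temperature protect the ester and the thermally labile cyclodeca-1,5-diene.

Step 19
Reactants: 27 germacradiene
Product: 28 8-hydroxy ethyl ester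
Conditions: HF·pyridine, pyridine, THF, 0 °C
Reagents that add atoms: none
Why: Pyridine-buffered HF·pyridine removes the secondary triethylsilyl ether much faster than the hindered secondary TBS and the primary TIPS ethers and is too weakly acidic to trigger transannular cyclisation.

Step 20
Reactants: 28 8-hydroxy ethyl ester
Product: 29 trans-fused 8,12-olide
Conditions: pyridinium p-toluenesulfonate (10 mol%), CH2Cl2, rt
Reagents that add atoms: none
Why: Mild acid-catalysed lactonisation (intramolecular transesterification, 5-exo-trig) of the γ-hydroxy ester gives the trans-fused 8,12-olide, since C8–OH and the C7 arm are trans and C6 is still silylated.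

Step 21
Reactants: 29 trans-fused 8,12-olide
Product: 33 α-methylene lactone, via lithium enolate 30 (not isolated), via Mannich base 31 (not isolated), via trimethylammonium iodide 32 (not isolated)
Conditions: LiN(iPr)2, THF, −78 °C; CH2=NMe2 iodide, −78 to 0 °C; then MeI, THF/MeOH, rt; then aq. NaHCO3, EtOAc, rt
Reagents that add atoms: dimethylmethyleneammonium iodide, C=[N+](C)C.[I-]
Why: Mannich reaction of the lactone lithium enolate with the iminium salt, N-methylation and Hofmann-type elimination is the standard α-methylenation of γ-lactones and brings in C13, the C11 centre being lost on elimination.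

Step 22
Reactants: 33 α-methylene lactone
Product: 34 6,15-diol
Conditions: Bu4NF, AcOH (1:1), THF, 0 °C to rt
Reagents that add atoms: none
Why: Fluoride cleaves both remaining silyl ethers, and buffering with acetic acid suppresses alkoxide-mediated translactonisation to the 6,12-olide and conjugate addition to the methylene lactone.

Step 23
Reactants: 34 6,15-diol
Product: 35 3-O-PMB ether of the target
Conditions: isovaleric anhydride, DMAP, Et3N, CH2Cl2, 0 °C to rt
Reagents that add atoms: isovaleric anhydride, CC(C)CC(=O)OC(=O)CC(C)C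
Why: DMAP-catalysed acylation esterifies the primary C15 and the secondary C6 hydroxyl with the anhydride while C3 remains masked as its PMB ether.

Step 24
Reactants: 35 3-O-PMB ether of the target
Product: 36 CNP0317194.1
Conditions: DDQ, CH2Cl2/NaH2PO4–Na2HPO4 buffer (pH 7), 0 °C
Reagents that add atoms: none
Why: Oxidative cleavage of the PMB ether by DDQ (benzylic hydride abstraction, hydrolysis of the oxocarbenium ion) frees the C3 hydroxyl under buffered conditions that leave the two esters, the methylene lactone and both ring alkenes untouched.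

Compound list
1 | methyl propiolate | C#CC(=O)OC | starting material
2 | methyl (E)-3-(4-methoxybenzyloxy)acrylate | COC(=O)/C=C/OCc1ccc(OC)cc1 | intermediate
3 | methyl 3-acetoxy-2-iodo-3-(4-methoxybenzyloxy)propanoate (diastereomer mixture, not isolated) | COC(=O)C(I)C(OC(C)=O)OCc1ccc(OC)cc1 | intermediate
4 | methyl (Z)-2-iodo-3-(4-methoxybenzyloxy)acrylate (iodine cis to OPMB) | COC(=O)/C(I)=C/OCc1ccc(OC)cc1 | intermediate
5 | (Z)-2-iodo-3-(4-methoxybenzyloxy)prop-2-en-1-ol | OC/C(I)=C/OCc1ccc(OC)cc1 | intermediate
6 | (Z)-2-iodo-3-(4-methoxybenzyloxy)allyl triisopropylsilyl ether (iodine cis to OPMB) | I/C(CO[Si](C(C)C)(C(C)C)C(C)C)=C\OCc1ccc(OC)cc1 | intermediate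
7 | ethyl 2-(4-oxocyclohexyl)acetate | CCOC(=O)CC1CCC(=O)CC1 | starting material
8 | ethyl 2-[(1S)-4-(trimethylsilyloxy)cyclohex-3-en-1-yl]acetate | C[Si](C)(C)OC1=CC[C@@H](CC(=O)OCC)CC1 | intermediate
9 | ethyl 2-[(1R)-4-oxocyclohex-2-en-1-yl]acetate | O=C1C=C[C@@H](CC(=O)OCC)CC1 | intermediate
10 | ethyl 2-(2,3-epoxy-4-oxocyclohexyl)acetate, C8,C9-oxirane trans to the C7 arm (7R,8R,9R by germacrane numbers) | O=C1[C@@H]2O[C@@H]2[C@@H](CC(=O)OCC)CC1 | intermediate
11 | trimethylsilyl enol ether of 10 toward C5 (C10=C5), oxirane intact | C[Si](C)(C)OC1=CC[C@H](CC(=O)OCC)[C@H]2O[C@@H]12 | intermediate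
12 | ethyl 2-(5,6-epoxy-4-oxocyclohex-2-en-1-yl)acetate: C5=C6 enone, C8,C9-oxirane trans to the C7 arm | O=C1[C@@H]2O[C@@H]2[C@@H](CC(=O)OCC)C=C1 | intermediate
13 | 12 with iodine on C5 (2-iodo epoxy enone) | O=C1[C@@H]2O[C@@H]2[C@@H](CC(=O)OCC)C=C1I | intermediate
14 | (Z)-alkenyllithium from 6 (lithium in place of iodine, not isolated) | [Li]/C(CO[Si](C(C)C)(C(C)C)C(C)C)=C\OCc1ccc(OC)cc1 | intermediate
15 | (Z)-alkenylzinc bromide from 14 (not isolated) | Br[Zn]/C(CO[Si](C(C)C)(C(C)C)C(C)C)=C\OCc1ccc(OC)cc1 | intermediate
16 | epoxy enone 12 bearing the E-alkoxypropenyl group on C5 (C4–C5 bond, OPMB cis to C5) | O=C1[C@@H]2O[C@@H]2[C@@H](CC(=O)OCC)C=C1/C(CO[Si](C(C)C)(C(C)C)C(C)C)=C\OCc3ccc(OC)cc3 | intermediate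
17 | syn bis-epoxy ketone: C8,C9- and C5,C6-oxiranes both trans to the C7 arm, Z-alkoxypropenyl group on C5 | O=C1[C@@H]2O[C@@H]2[C@@H](CC(=O)OCC)[C@@H]3O[C@]13/C(CO[Si](C(C)C)(C(C)C)C(C)C)=C\OCc4ccc(OC)cc4 | intermediate
18 | keto diol: C10 ketone, C5 E-alkoxypropenyl cis to the arm, C6–OH and C8–OH trans to the arm, all equatorial | O=C1C[C@H](O)[C@@H](CC(=O)OCC)[C@H](O)[C@H]1/C(CO[Si](C(C)C)(C(C)C)C(C)C)=C\OCc2ccc(OC)cc2 | intermediate
19 | 8-O-triethylsilyl ether of 18 (C6–OH free) | O=C1C[C@H](O[Si](CC)(CC)CC)[C@@H](CC(=O)OCC)[C@H](O)[C@H]1/C(CO[Si](C(C)C)(C(C)C)C(C)C)=C\OCc2ccc(OC)cc2 | intermediate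
20 | 6-O-tert-butyldimethylsilyl-8-O-triethylsilyl ketone, all-equatorial (5R,6S,7R,8S) | O=C1C[C@H](O[Si](CC)(CC)CC)[C@@H](CC(=O)OCC)[C@H](O[Si](C)(C)C(C)(C)C)[C@H]1/C(CO[Si](C(C)C)(C(C)C)C(C)C)=C\OCc2ccc(OC)cc2 | intermediate
21 | vinylmagnesium bromide | C=C[Mg]Br | starting material
22 | vinylcerium dichloride (not isolated) | C=C[Ce](Cl)Cl | intermediate
23 | C10 vinyl carbinol: vinyl equatorial and trans to the C5 group, hydroxyl axial (5R,6S,7R,8S,10R) | C=C[C@]1(O)C[C@H](O[Si](CC)(CC)CC)[C@@H](CC(=O)OCC)[C@H](O[Si](C)(C)C(C)(C)C)[C@H]1/C(CO[Si](C(C)C)(C(C)C)C(C)C)=C\OCc2ccc(OC)cc2 | intermediate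
24 | potassium alkoxide of 23 (not isolated) | C=C[C@]1(O[K])C[C@H](O[Si](CC)(CC)CC)[C@@H](CC(=O)OCC)[C@H](O[Si](C)(C)C(C)(C)C)[C@H]1/C(CO[Si](C(C)C)(C(C)C)C(C)C)=C\OCc2ccc(OC)cc2 | intermediate
25 | potassium C1(10) enolate of the ring-expanded ten-membered ketone (not isolated) | CCOC(=O)C[C@@H]1[C@@H](O[Si](CC)(CC)CC)C/C(O[K])=C/C[C@@H](OCc2ccc(OC)cc2)/C(CO[Si](C(C)C)(C(C)C)C(C)C)=C/[C@H]1O[Si](C)(C)C(C)(C)C | intermediate
26 | ten-membered enol triflate: C10–OTf, C3–OPMB, C15–OTIPS, C6–OTBS, C8–OTES, ethyl ester arm; C1(10) and C4(5) alkenes ring-trans (the triflate alkene is formally Z by the sequence rule); 3R,6R,7R,8S | CCOC(=O)C[C@@H]1[C@@H](O[Si](CC)(CC)CC)C/C(OS(=O)(=O)C(F)(F)F)=C/C[C@@H](OCc2ccc(OC)cc2)/C(CO[Si](C(C)C)(C(C)C)C(C)C)=C/[C@H]1O[Si](C)(C)C(C)(C)C | intermediate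
27 | (1(10)E,4E)-germacradiene with C14 methyl on C10, otherwise as 26 | CCOC(=O)C[C@@H]1[C@@H](O[Si](CC)(CC)CC)C/C(C)=C/C[C@@H](OCc2ccc(OC)cc2)/C(CO[Si](C(C)C)(C(C)C)C(C)C)=C/[C@H]1O[Si](C)(C)C(C)(C)C | intermediate
28 | 8-hydroxy ethyl ester (TES removed from 27) | CCOC(=O)C[C@@H]1[C@@H](O)C/C(C)=C/C[C@@H](OCc2ccc(OC)cc2)/C(CO[Si](C(C)C)(C(C)C)C(C)C)=C/[C@H]1O[Si](C)(C)C(C)(C)C | intermediate
29 | trans-fused 8,12-olide with C11 still CH2; 3-OPMB, 6-OTBS, 15-OTIPS | C1C(=O)O[C@H]2C/C(C)=C/C[C@@H](OCc3ccc(OC)cc3)/C(CO[Si](C(C)C)(C(C)C)C(C)C)=C/[C@@H](O[Si](C)(C)C(C)(C)C)[C@H]12 | intermediate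
30 | lithium enolate of lactone 29 (not isolated) | C1=C(O[Li])O[C@H]2C/C(C)=C/C[C@@H](OCc3ccc(OC)cc3)/C(CO[Si](C(C)C)(C(C)C)C(C)C)=C/[C@@H](O[Si](C)(C)C(C)(C)C)[C@H]12 | intermediate
31 | 11-(dimethylaminomethyl) lactone, C11 epimers (not isolated) | CN(C)CC1C(=O)O[C@H]2C/C(C)=C/C[C@@H](OCc3ccc(OC)cc3)/C(CO[Si](C(C)C)(C(C)C)C(C)C)=C/[C@@H](O[Si](C)(C)C(C)(C)C)[C@H]12 | intermediate
32 | trimethylammonium iodide of 31 (not isolated) | C[N+](C)(C)CC1C(=O)O[C@H]2C/C(C)=C/C[C@@H](OCc3ccc(OC)cc3)/C(CO[Si](C(C)C)(C(C)C)C(C)C)=C/[C@@H](O[Si](C)(C)C(C)(C)C)[C@H]12.[I-] | intermediate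
33 | α-methylene 8,12-olide; 3-OPMB, 6-OTBS, 15-OTIPS | C=C1C(=O)O[C@H]2C/C(C)=C/C[C@@H](OCc3ccc(OC)cc3)/C(CO[Si](C(C)C)(C(C)C)C(C)C)=C/[C@@H](O[Si](C)(C)C(C)(C)C)[C@H]12 | intermediate
34 | 6,15-diol of the α-methylene lactone, 3-OPMB | C=C1C(=O)O[C@H]2C/C(C)=C/C[C@@H](OCc3ccc(OC)cc3)/C(CO)=C/[C@@H](O)[C@H]12 | intermediate
35 | 6,15-bis(3-methylbutanoate), 3-O-PMB ether of the target | C=C1C(=O)O[C@H]2C/C(C)=C/C[C@@H](OCc3ccc(OC)cc3)/C(COC(=O)CC(C)C)=C/[C@@H](OC(=O)CC(C)C)[C@H]12 | intermediate
36 | CNP0317194.1: (3R,6R,7R,8S,1(10)E,4E)-3-hydroxy-6,15-bis(3-methylbutanoyloxy)germacra-1(10),4,11(13)-trien-12,8-olide | C=C1C(=O)O[C@H]2C/C(C)=C/C[C@@H](O)/C(COC(=O)CC(C)C)=C/[C@@H](OC(=O)CC(C)C)[C@H]12 | target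

Total step count: 24.
Longest linear sequence: 20 steps (7 to 36, steps 5 to 24); the alkenyl iodide 6 takes 4 steps and joins at step 11.

Steps most likely to fail

Step 17. The pseudo-axial alkoxy group may slow the rearrangement, and in that time proton exchange through the ester α-position can move the enolate from C1 to C9, after which the C8 silyloxy group is lost by elimination. O-sulfonylation of the crown-complexed potassium enolate may also be too slow to freeze the regiochemistry. The fallback sets out from 23. The alkoxide is rearranged as before, but enolate 25 is quenched at −78 °C with TMSCl and Et3N, the fastest trap for a medium-ring enolate, and the C1(10) trimethylsilyl enol ether F1 is isolated by non-aqueous work-up. F1 is then treated with CsF and N-phenyltriflimide in 1,2-dimethoxyethane at rt. Fluoride releases the enolate regiospecifically in the presence of the sulfonylating agent and with no base that could equilibrate it, and the route is rejoined at 26.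

Step 12. Conjugate addition of the peroxide to the α-substituted dienone is slow, so base-induced deprotonation at C7, followed by oxirane opening and aromatisation, can compete. The facial preference also rests on the C7 arm outweighing the oxirane already present on the attacked face. The fallback sets out from 16 and replaces the oxygen nucleophile by a ligand-controlled boron nucleophile under nearly neutral conditions. Copper-catalysed conjugate borylation (CuCl, NaOtBu, a Segphos-type bisphosphine chosen to reinforce delivery anti to the arm, B2pin2, MeOH, THF, 0 °C), followed by brief Et3N equilibration of C5, should give the C6 pinacol boronate F2. Oxidation with NaBO3·4H2O in THF/water, with retention at C6, gives the 6-hydroxy C8,C9-epoxy ketone F3. A single SmI2/MeOH opening at −90 °C of the one remaining oxirane then returns to the route at 18.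

Step 13. The second reduction may stall, the doubly β-hydroxylated ketone may undergo retro-aldol cleavage or dehydration in the presence of the Lewis acidic samarium salts, and the subsequent monosilylation depends on a modest steric difference between two secondary hydroxyls. The fallback sets out from 17 and opens the oxiranes one at a time with protection in between. Na[PhSeB(OEt)3] (from PhSeSePh and NaBH4 in EtOH, buffered with AcOH, 0 °C) attacks the carbonyl-bound oxirane carbon by direct displacement, which is possible only at the secondary C9 and not at the quaternary C5, and gives the 8-hydroxy C5,C6-epoxy ketone F4. TESCl and imidazole give its triethylsilyl ether F5. SmI2/MeOH at −90 °C then opens the remaining oxirane, with protonation at C5, and returns to the route at 19 without any site-selective silylation.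

Further compounds
F1 | step 17 | C1(10) trimethylsilyl enol ether of the ring-expanded ten-membered ketone | CCOC(=O)C[C@@H]1[C@@H](O[Si](CC)(CC)CC)C/C(O[Si](C)(C)C)=C/C[C@@H](OCc2ccc(OC)cc2)/C(CO[Si](C(C)C)(C(C)C)C(C)C)=C/[C@H]1O[Si](C)(C)C(C)(C)C
F2 | step 12 | C6 pinacol boronate of the C8,C9-epoxy ketone (boron trans to the C7 arm, C5 alkenyl group equatorial) | O=C1[C@@H]2O[C@@H]2[C@@H](CC(=O)OCC)[C@H](B3OC(C)(C)C(C)(C)O3)[C@H]1/C(CO[Si](C(C)C)(C(C)C)C(C)C)=C\OCc4ccc(OC)cc4
F3 | step 12 | 6-hydroxy C8,C9-epoxy ketone (C6–OH trans to the C7 arm) | O=C1[C@@H]2O[C@@H]2[C@@H](CC(=O)OCC)[C@H](O)[C@H]1/C(CO[Si](C(C)C)(C(C)C)C(C)C)=C\OCc3ccc(OC)cc3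
F4 | step 13 | 8-hydroxy C5,C6-epoxy ketone (C8–OH trans to the C7 arm) | O=C1C[C@H](O)[C@@H](CC(=O)OCC)[C@@H]2O[C@]12/C(CO[Si](C(C)C)(C(C)C)C(C)C)=C\OCc3ccc(OC)cc3
F5 | step 13 | 8-triethylsilyloxy C5,C6-epoxy ketone | O=C1C[C@H](O[Si](CC)(CC)CC)[C@@H](CC(=O)OCC)[C@@H]2O[C@]12/C(CO[Si](C(C)C)(C(C)C)C(C)C)=C\OCc3ccc(OC)cc3
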